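**Plan** (flavanone numbering O1, C2, C3, C4, C4a, C5–C8, C8a; ring A = benzo ring, ring B = 4-hydroxyphenyl, ring C = pyranone; piperidine atoms primed)
- Retrosynthetic cuts, in order: the three O–benzyl bonds and the C4 carbonyl (back to a silyl-protected carbinol); the C8a–O1 bond; C3–C4 (aldol); C4–C4a (formylation); N–CH3, N1'–C6' and C2'–C3' of the piperidine; the aryl–O bonds at C5 and C7.
- Enabling feature: O1 is bonded to the aromatic carbon C8a of ring A and to the benzylic carbon C2, so ring C can be closed at the aryl–oxygen bond from a C8a bromide and a finished C2 carbinol, with no bond to C2 made or broken.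
- Forward order: ring A is bought; the piperidine ring is built on its aldehyde carbon; C4 is added beside bromine; C3, C2 and ring B arrive by aldol addition; ring C closes last; then the oxidation level and protecting groups are adjusted.
- Stereochemistry: C2' comes from a Grignard addition directed by the (R)-tert-butanesulfinyl group; C2 comes from catalyst-controlled transfer hydrogenation with the (S,S)-TsDPEN ruthenium complex; C4 is left uncontrolled because it ends as a carbonyl.

Key step: step 10

Remark: C4 is carried as both epimers from 17 to 21; they converge on the ketone in step 12, so no separation is planned.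

**Step 1**
Reactants: 1 4-bromo-2,6-difluorobenzaldehyde; 2 benzyl alcohol
Product: 5 2,6-bis(benzyloxy)-4-bromobenzaldehyde, via sodium benzyloxide 3 (not isolated), via 2-(benzyloxy)-4-bromo-6-fluorobenzaldehyde 4 (not isolated)
Conditions: 2 (2.2 equiv), NaH, THF, 0 °C; then 1, 0 → 40 °C
Reagents that add atoms: none
Why: Nucleophilic aromatic substitution by addition–elimination should replace both fluorides, which lie ortho to the formyl group that stabilises the Meisenheimer intermediates, while bromide is a far poorer leaving group and stays.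

**Step 2**
Reactants: 5 2,6-bis(benzyloxy)-4-bromobenzaldehyde
Product: 6 (R)-N-[(E)-(2,6-bis(benzyloxy)-4-bromophenyl)methylidene]-2-methylpropane-2-sulfinamide
Conditions: (R)-tert-butanesulfinamide, Ti(OEt)4, THF, 65 °C
Reagents that add atoms: (R)-tert-butanesulfinamide, CC(C)(C)[S@@](=O)N
Why: Condensation of an aldehyde with a sulfinamide to the (E)-N-sulfinyl aldimine, in which Ti(OEt)4 acts as Lewis acid and water scavenger, should succeed even with a doubly ortho-substituted benzaldehyde.

**Step 3**
Reactants: 6 (R)-N-sulfinyl aldimine; 7 1-bromo-4-chlorobutane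
Product: 9 (R)-N-{(1S)-1-[2,6-bis(benzyloxy)-4-bromophenyl]-5-chloropentyl}-2-methylpropane-2-sulfinamide, via 4-chlorobutylmagnesium bromide 8 (not isolated)
Conditions: 7, Mg, THF, 25 °C; then 6, CH2Cl2, −48 → 0 °C; aq NH4Cl
Reagents that add atoms: none
Why: Grignard addition to an N-tert-butanesulfinyl aldimine in a non-coordinating solvent should pass through a six-membered chair transition state with magnesium bound to the sulfinyl oxygen and tert-butyl equatorial, so the (R)-sulfinyl group sends the alkyl group to the Si face and sets the (S) centre that becomes C2'.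

**Step 4**
Reactants: 9 chloropentyl sulfinamide
Product: 11 (2S)-2-[2,6-bis(benzyloxy)-4-bromophenyl]piperidine, via (1S)-1-[2,6-bis(benzyloxy)-4-bromophenyl]-5-chloropentan-1-aminium chloride 10 (not isolated)
Conditions: HCl, MeOH/dioxane, 25 °C; evaporate; then K2CO3, NaI (cat.), MeCN, 80 °C
Reagents that add atoms: none
Why: Acid methanolysis of the S–N bond frees the primary amine without touching the stereocentre, and after neutralisation the amine closes the piperidine by intramolecular SN2 N-alkylation at the primary chloride (6-exo-tet, assisted by iodide exchange).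

**Step 5**
Reactants: 11 (2S)-2-arylpiperidine
Product: 12 (2S)-2-[2,6-bis(benzyloxy)-4-bromophenyl]-1-methylpiperidine
Conditions: aq HCHO, NaBH(OAc)3, ClCH2CH2Cl, 25 °C
Reagents that add atoms: formaldehyde, C=O
Why: Reductive amination, in which the secondary amine and formaldehyde form an iminium ion that NaBH(OAc)3 reduces, should methylate nitrogen once without quaternisation and leave the adjacent stereocentre untouched.

**Step 6**
Reactants: 12 N-methylpiperidine aryl bromide
Product: 14 2,4-bis(benzyloxy)-6-bromo-3-[(2S)-1-methylpiperidin-2-yl]benzaldehyde, via {2,4-bis(benzyloxy)-6-bromo-3-[(2S)-1-methylpiperidin-2-yl]phenyl}lithium 13 (not isolated)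
Conditions: LDA, THF, −78 °C; then DMF, −78 °C; aq NH4Cl
Reagents that add atoms: N,N-dimethylformamide, CN(C)C=O
Why: Directed ortho-lithiation and formylation should work because the two remaining ring protons are equivalent and each lies between bromine and a benzyloxy group, which makes it acidic enough for a lithium amide that deprotonates at −78 °C without bromine–lithium exchange, and DMF traps the aryllithium before lithium bromide can be lost.

**Step 7**
Reactants: 14 aldehyde; 15 1-[4-(benzyloxy)phenyl]ethanone
Product: 17 3-{2,4-bis(benzyloxy)-6-bromo-3-[(2S)-1-methylpiperidin-2-yl]phenyl}-1-[4-(benzyloxy)phenyl]-3-hydroxypropan-1-one (both C3 epimers), via lithium 1-[4-(benzyloxy)phenyl]ethenolate 16 (not isolated)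
Conditions: 15, LDA, THF, −78 °C; then 14, −78 °C; AcOH quench at −78 °C
Reagents that add atoms: none
Why: Aldol addition of a preformed lithium enolate to a non-enolisable aldehyde, quenched cold to prevent retro-aldol cleavage and dehydration, forms the C3–C4 bond, and the new carbinol centre needs no control because it ends as the C4 carbonyl.

**Step 8**
Reactants: 17 β-hydroxy ketone
Product: 18 3-{2,4-bis(benzyloxy)-6-bromo-3-[(2S)-1-methylpiperidin-2-yl]phenyl}-1-[4-(benzyloxy)phenyl]-3-[(tert-butyldimethylsilyl)oxy]propan-1-one (both C3 epimers)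
Conditions: TBSOTf, 2,6-lutidine, CH2Cl2, −78 → 0 °C
Reagents that add atoms: tert-butyldimethylsilyl trifluoromethanesulfonate, CC(C)(C)[Si](C)(C)OS(=O)(=O)C(F)(F)F
Why: Silylation of a hindered secondary alcohol with a silyl triflate and a non-nucleophilic pyridine base blocks retro-aldol and chalcone formation and keeps this benzylic oxygen away from palladium in the ring closure.

**Step 9**
Reactants: 18 β-silyloxy ketone
Product: 19 (1S)-3-{2,4-bis(benzyloxy)-6-bromo-3-[(2S)-1-methylpiperidin-2-yl]phenyl}-1-[4-(benzyloxy)phenyl]-3-[(tert-butyldimethylsilyl)oxy]propan-1-ol (both C3 epimers)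
Conditions: RuCl(p-cymene)[(S,S)-TsDPEN] (cat.), HCO2H/Et3N, CH2Cl2, 25 °C
Reagents that add atoms: none
Why: Noyori asymmetric transfer hydrogenation delivers hydride and proton through a six-membered outer-sphere transition state in which the ketone aryl ring sits under the p-cymene ligand, which for aryl alkyl ketones gives the (S)-carbinol under catalyst control whatever the configuration at the silyloxy carbon, and the aryl bromide, silyl ether and benzyl ethers are not touched.

**Step 10**
Reactants: 19 (1S)-bromo carbinol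
Product: 20 (2S)-5,7-bis(benzyloxy)-2-[4-(benzyloxy)phenyl]-4-[(tert-butyldimethylsilyl)oxy]-6-[(2S)-1-methylpiperidin-2-yl]chromane (both C4 epimers)
Conditions: Pd(OAc)2 (cat.), 2-(di-tert-butylphosphino)-1,1'-binaphthyl, Cs2CO3, toluene, 80 °C
Reagents that add atoms: none
Why: Zerovalent palladium formed in situ from Pd(OAc)2 and the phosphine inserts into the C8a–Br bond, the C2 hydroxyl is deprotonated by Cs2CO3 and replaces bromide on divalent palladium, and C–O reductive elimination from the seven-membered oxapalladacycle forms the C8a–O1 bond. The closest known reaction type is the palladium-catalysed intramolecular etherification of aryl bromides with secondary alcohols (Buchwald–Hartwig C–O coupling), which is established for chromans. Ring C closes as a six-membered ring in a formally 6-exo mode, the alkoxide oxygen being joined to the aryl carbon of ring A. No stereocentre is created: C2 keeps its (S) configuration because none of its four bonds takes part, and C4 stays a mixture that is removed later. The selectivity needed is reductive elimination over β-hydride loss from the palladium alkoxide, which the bulky electron-rich di-tert-butyl biaryl phosphine should secure by crowding the metal, while the silyl group at C4 keeps the nearer benzylic oxygen from forming a five-membered chelate that would divert the catalyst. The benzyloxy groups are meta to bromine and so leave the bromide reactive enough for insertion, and the tertiary amine, silyl ether and benzyl ethers are inert to the carbonate base.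

**Step 11**
Reactants: 20 silyl-protected chromane
Product: 21 (2S)-5,7-bis(benzyloxy)-2-[4-(benzyloxy)phenyl]-6-[(2S)-1-methylpiperidin-2-yl]chroman-4-ol (both C4 epimers)
Conditions: TBAF, THF, 0 → 25 °C
Reagents that add atoms: none
Why: Fluoride-induced cleavage of the silyl ether, driven by the strength of the Si–F bond, proceeds under basic conditions that do not ionise the electron-rich benzylic C4–O bond.

**Step 12**
Reactants: 21 chroman-4-ol
Product: 22 (2S)-5,7-bis(benzyloxy)-2-[4-(benzyloxy)phenyl]-6-[(2S)-1-methylpiperidin-2-yl]chroman-4-one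
Conditions: Dess–Martin periodinane, NaHCO3, CH2Cl2, 0 → 25 °C
Reagents that add atoms: none
Why: Dess–Martin oxidation of the secondary benzylic alcohol under buffered, near-neutral conditions converges both C4 epimers on one flavanone without enolisation towards C2 or opening of ring C.

**Step 13**
Reactants: 22 tribenzyl flavanone
Product: 23 (2S)-5,7-dihydroxy-2-(4-hydroxyphenyl)-6-[(2S)-1-methylpiperidin-2-yl]chroman-4-one
Conditions: H2 (1 atm), Pd/C, EtOAc/MeOH, 25 °C
Reagents that add atoms: none
Why: Catalytic hydrogenolysis of the three aryl benzyl ethers under neutral conditions at atmospheric pressure should be much faster than cleavage of the cyclic benzylic C2–O1 and C2'–N bonds or reduction of the hydrogen-bonded aryl ketone, so the free flavanone is released with both stereocentres intact.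

**Compound list**
1 | 4-bromo-2,6-difluorobenzaldehyde | O=Cc1c(F)cc(Br)cc1F | starting material
2 | benzyl alcohol | OCc1ccccc1 | starting material
3 | sodium benzyloxide | [Na+].[O-]Cc1ccccc1 | intermediate
4 | 2-(benzyloxy)-4-bromo-6-fluorobenzaldehyde | O=Cc1c(F)cc(Br)cc1OCc1ccccc1 | intermediate
5 | 2,6-bis(benzyloxy)-4-bromobenzaldehyde | O=Cc1c(OCc2ccccc2)cc(Br)cc1OCc1ccccc1 | intermediate
6 | (R)-N-[(E)-(2,6-bis(benzyloxy)-4-bromophenyl)methylidene]-2-methylpropane-2-sulfinamide | CC(C)(C)[S@@](=O)/N=C/c1c(OCc2ccccc2)cc(Br)cc1OCc1ccccc1 | intermediate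
7 | 1-bromo-4-chlorobutane | ClCCCCBr | starting material
8 | 4-chlorobutylmagnesium bromide | ClCCCC[Mg]Br | intermediate
9 | (R)-N-{(1S)-1-[2,6-bis(benzyloxy)-4-bromophenyl]-5-chloropentyl}-2-methylpropane-2-sulfinamide | CC(C)(C)[S@@](=O)N[C@@H](CCCCCl)c1c(OCc2ccccc2)cc(Br)cc1OCc1ccccc1 | intermediate
10 | (1S)-1-[2,6-bis(benzyloxy)-4-bromophenyl]-5-chloropentan-1-aminium chloride | [Cl-].[NH3+][C@@H](CCCCCl)c1c(OCc2ccccc2)cc(Br)cc1OCc1ccccc1 | intermediate
11 | (2S)-2-[2,6-bis(benzyloxy)-4-bromophenyl]piperidine | N1CCCC[C@H]1c1c(OCc2ccccc2)cc(Br)cc1OCc1ccccc1 | intermediate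
12 | (2S)-2-[2,6-bis(benzyloxy)-4-bromophenyl]-1-methylpiperidine | CN1CCCC[C@H]1c1c(OCc2ccccc2)cc(Br)cc1OCc1ccccc1 | intermediate
13 | {2,4-bis(benzyloxy)-6-bromo-3-[(2S)-1-methylpiperidin-2-yl]phenyl}lithium | CN1CCCC[C@H]1c1c(OCc2ccccc2)cc(Br)c([Li])c1OCc1ccccc1 | intermediate
14 | 2,4-bis(benzyloxy)-6-bromo-3-[(2S)-1-methylpiperidin-2-yl]benzaldehyde | CN1CCCC[C@H]1c1c(OCc2ccccc2)cc(Br)c(C=O)c1OCc1ccccc1 | intermediate
15 | 1-[4-(benzyloxy)phenyl]ethanone | CC(=O)c1ccc(OCc2ccccc2)cc1 | starting material
16 | lithium 1-[4-(benzyloxy)phenyl]ethenolate | C=C(O[Li])c1ccc(OCc2ccccc2)cc1 | intermediate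
17 | 3-{2,4-bis(benzyloxy)-6-bromo-3-[(2S)-1-methylpiperidin-2-yl]phenyl}-1-[4-(benzyloxy)phenyl]-3-hydroxypropan-1-one, both C3 epimers | CN1CCCC[C@H]1c1c(OCc2ccccc2)cc(Br)c(C(O)CC(=O)c2ccc(OCc3ccccc3)cc2)c1OCc1ccccc1 | intermediate
18 | 3-{2,4-bis(benzyloxy)-6-bromo-3-[(2S)-1-methylpiperidin-2-yl]phenyl}-1-[4-(benzyloxy)phenyl]-3-[(tert-butyldimethylsilyl)oxy]propan-1-one, both C3 epimers | CN1CCCC[C@H]1c1c(OCc2ccccc2)cc(Br)c(C(O[Si](C)(C)C(C)(C)C)CC(=O)c2ccc(OCc3ccccc3)cc2)c1OCc1ccccc1 | intermediate
19 | (1S)-3-{2,4-bis(benzyloxy)-6-bromo-3-[(2S)-1-methylpiperidin-2-yl]phenyl}-1-[4-(benzyloxy)phenyl]-3-[(tert-butyldimethylsilyl)oxy]propan-1-ol, both C3 epimers | CN1CCCC[C@H]1c1c(OCc2ccccc2)cc(Br)c(C(O[Si](C)(C)C(C)(C)C)C[C@H](O)c2ccc(OCc3ccccc3)cc2)c1OCc1ccccc1 | intermediate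
20 | (2S)-5,7-bis(benzyloxy)-2-[4-(benzyloxy)phenyl]-4-[(tert-butyldimethylsilyl)oxy]-6-[(2S)-1-methylpiperidin-2-yl]chromane, both C4 epimers | CN1CCCC[C@H]1c1c(OCc2ccccc2)cc2c(c1OCc1ccccc1)C(O[Si](C)(C)C(C)(C)C)C[C@@H](c1ccc(OCc3ccccc3)cc1)O2 | intermediate
21 | (2S)-5,7-bis(benzyloxy)-2-[4-(benzyloxy)phenyl]-6-[(2S)-1-methylpiperidin-2-yl]chroman-4-ol, both C4 epimers | CN1CCCC[C@H]1c1c(OCc2ccccc2)cc2c(c1OCc1ccccc1)C(O)C[C@@H](c1ccc(OCc3ccccc3)cc1)O2 | intermediate
22 | (2S)-5,7-bis(benzyloxy)-2-[4-(benzyloxy)phenyl]-6-[(2S)-1-methylpiperidin-2-yl]chroman-4-one | CN1CCCC[C@H]1c1c(OCc2ccccc2)cc2c(c1OCc1ccccc1)C(=O)C[C@@H](c1ccc(OCc3ccccc3)cc1)O2 | intermediate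
23 | (2S)-5,7-dihydroxy-2-(4-hydroxyphenyl)-6-[(2S)-1-methylpiperidin-2-yl]chroman-4-one | CN1CCCC[C@H]1c1c(O)cc2c(c1O)C(=O)C[C@@H](c1ccc(O)cc1)O2 | target

**Totals**
Total step count: 13. Longest linear sequence: 13 steps, from 1 to 23.

**Steps most likely to fail**

Step 10. β-Hydride loss from the palladium alkoxide may be faster than C–O reductive elimination, which would oxidise the C2 carbinol and replace bromine by hydrogen. The carbonate base may also shuttle the silyl group between the two 1,3-related oxygens. The fallback closes ring C at its other C–O bond by a Mitsunobu reaction and sets out from ketone 18. Miyaura borylation (B2pin2, PdCl2(dppf), KOAc, dioxane, 90 °C) should give the aryl pinacol boronate F1. Oxidation with NaBO3·4H2O in THF/H2O should give the phenol F2. Transfer hydrogenation with the enantiomeric complex RuCl(p-cymene)[(R,R)-TsDPEN] should give the (1R)-carbinol F3. PPh3 and DIAD in THF at 0 °C should then join the phenol oxygen to C2 by SN2 displacement with inversion, which returns to the route at 20 with the (2S) configuration. The price is some risk of ionisation at the 4-benzyloxybenzylic carbon, so the reaction would be run cold and dilute.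

Step 3. The ortho-benzyloxy oxygens may compete with the sulfinyl oxygen for magnesium and erode facial selectivity. Addition to the doubly ortho-substituted imine may also be slow enough for the chloroalkyl Grignard reagent to alkylate itself. The fallback builds the ring by allylation and metathesis and sets out from imine 6. Indium powder and allyl bromide in THF at 60 °C (Barbier-type allylation through an indium-bound chair, Si-face attack as before) should give the homoallylic sulfinamide F4. N-Allylation (LiHMDS, allyl bromide, DMF, 0 → 25 °C) should give the N-allyl diene F5. Ring-closing metathesis with the second-generation Grubbs catalyst in CH2Cl2 at 40 °C should give the N-sulfinyl tetrahydropyridine F6. HCl in MeOH should release the free tetrahydropyridine F7. Diimide (2-nitrobenzenesulfonyl hydrazide, Et3N, CH2Cl2, 25 °C) should then saturate the ring alkene without touching the aryl bromide or the benzyl ethers, which returns to the route at piperidine 11.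

Step 6. The ortho-bromo aryllithium may lose lithium bromide to an aryne on slight warming, or take a proton from a neighbouring benzylic OCH2 group and start a Wittig rearrangement. The fallback replaces deprotonation by electrophilic substitution and sets out from 12. Vilsmeier–Haack formylation (POCl3, DMF, 70 °C) should attack the same carbon, which is ortho to one benzyloxy group and para to the other, to give the aryl iminium chloride F8. Hydrolysis with aqueous NaOAc returns to the route at aldehyde 14.

**Further compounds**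
F1 | step 10 | 3-{2,4-bis(benzyloxy)-3-[(2S)-1-methylpiperidin-2-yl]-6-(4,4,5,5-tetramethyl-1,3,2-dioxaborolan-2-yl)phenyl}-1-[4-(benzyloxy)phenyl]-3-[(tert-butyldimethylsilyl)oxy]propan-1-one | CN1CCCC[C@H]1c1c(OCc2ccccc2)cc(B2OC(C)(C)C(C)(C)O2)c(C(O[Si](C)(C)C(C)(C)C)CC(=O)c2ccc(OCc3ccccc3)cc2)c1OCc1ccccc1
F2 | step 10 | 3-{2,4-bis(benzyloxy)-6-hydroxy-3-[(2S)-1-methylpiperidin-2-yl]phenyl}-1-[4-(benzyloxy)phenyl]-3-[(tert-butyldimethylsilyl)oxy]propan-1-one | CN1CCCC[C@H]1c1c(OCc2ccccc2)cc(O)c(C(O[Si](C)(C)C(C)(C)C)CC(=O)c2ccc(OCc3ccccc3)cc2)c1OCc1ccccc1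
F3 | step 10 | (1R)-3-{2,4-bis(benzyloxy)-6-hydroxy-3-[(2S)-1-methylpiperidin-2-yl]phenyl}-1-[4-(benzyloxy)phenyl]-3-[(tert-butyldimethylsilyl)oxy]propan-1-ol | CN1CCCC[C@H]1c1c(OCc2ccccc2)cc(O)c(C(O[Si](C)(C)C(C)(C)C)C[C@@H](O)c2ccc(OCc3ccccc3)cc2)c1OCc1ccccc1
F4 | step 3 | (R)-N-{(1S)-1-[2,6-bis(benzyloxy)-4-bromophenyl]but-3-en-1-yl}-2-methylpropane-2-sulfinamide | CC(C)(C)[S@@](=O)N[C@@H](CC=C)c1c(OCc2ccccc2)cc(Br)cc1OCc1ccccc1
F5 | step 3 | (R)-N-allyl-N-{(1S)-1-[2,6-bis(benzyloxy)-4-bromophenyl]but-3-en-1-yl}-2-methylpropane-2-sulfinamide | CC(C)(C)[S@@](=O)N(CC=C)[C@@H](CC=C)c1c(OCc2ccccc2)cc(Br)cc1OCc1ccccc1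
F6 | step 3 | (2S)-2-[2,6-bis(benzyloxy)-4-bromophenyl]-1-[(R)-tert-butylsulfinyl]-1,2,3,6-tetrahydropyridine | CC(C)(C)[S@@](=O)N1CC=CC[C@H]1c1c(OCc2ccccc2)cc(Br)cc1OCc1ccccc1
F7 | step 3 | (2S)-2-[2,6-bis(benzyloxy)-4-bromophenyl]-1,2,3,6-tetrahydropyridine | N1CC=CC[C@H]1c1c(OCc2ccccc2)cc(Br)cc1OCc1ccccc1
F8 | step 6 | N-({2,4-bis(benzyloxy)-6-bromo-3-[(2S)-1-methylpiperidin-2-yl]phenyl}methylidene)-N-methylmethanaminium chloride | CN1CCCC[C@H]1c1c(OCc2ccccc2)cc(Br)c(C=[N+](C)C)c1OCc1ccccc1.[Cl-]
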